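**Retrosynthetic overview**

- Target ⇐ acid-triggered isomerisation of a bis(quinone epoxide) ⇐ nucleophilic epoxidation of a bis(2-methoxy-3-methyl-1,4-benzoquinone) ⇐ peracid oxidation of 1,13-bis(3,5-dimethoxy-4-methylphenyl)tridecane.
- Key disconnection: both benzylic C–C bonds. The C13 tether is two aldehyde carbons plus 1,11-dibromoundecane. The aldehyde carbon of 3,5-dimethoxy-4-methylbenzaldehyde is made nucleophilic as the azo anion of its N-trityl hydrazone (a reversed-polarity d1 synthon) and alkylated at both ends of the dibromide; N2 and the trityl group leave in the same flask.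
- Regiochemistry comes from symmetry: the two methoxy groups flank the ring methyl, one becomes a quinone carbonyl and the other stays as OMe; the OH enters at the only ring C–H left, next to the chain.
- Ring order: no ring is constructed. Both six-membered rings are bought as arenes and converted to quinones, both ends at once, after the tether is in place.

Assumption: the target has no stereocentre and no stereogenic double bond, so it is one achiral compound and no enantioselective step is needed; tritylhydrazine hydrochloride is taken as a catalogue reagent.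

**Route**

Step 1
Reactants: 1 3,5-dimethoxy-4-methylbenzaldehyde
Product: 2 (E)-1-(3,5-dimethoxy-4-methylbenzylidene)-2-tritylhydrazine
Conditions: TrNHNH2·HCl (1.05 equiv), NaOAc (1.1 equiv), EtOH, 25 °C
Reagents that add atoms: tritylhydrazine hydrochloride, Cl.NNC(c1ccccc1)(c1ccccc1)c1ccccc1
Why: Hydrazone condensation of an unhindered aryl aldehyde with the free NH2 of tritylhydrazine, buffered so the acid-labile N–trityl bond survives, gives the E hydrazone because that geometry avoids the aryl/NH-trityl clash.

Step 2
Reactants: 2 (E)-1-(3,5-dimethoxy-4-methylbenzylidene)-2-tritylhydrazine (2.2 equiv); 3 1,11-dibromoundecane (1.0 equiv)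
Product: 6 1,13-bis(3,5-dimethoxy-4-methylphenyl)tridecane, via lithium azo anion 4 (not isolated), via bis(trityl azo) adduct 5 (not isolated)
Conditions: LiN(iPr)2 (2.2 equiv), THF, −78 °C; 3, DMPU, −78 → −30 °C; PhSH (10 equiv), −30 → 25 °C
Reagents that add atoms: none
Why: Baldwin-type azo-anion reductive alkylation, in which N-deprotonation gives an aza-allyl (azo) anion whose nitrogen is blocked by trityl, so the former aldehyde carbon displaces each primary bromide of 3 (SN2) and the benzylic trityl azo compound then loses N2 by homolysis on warming, the benzylic radical taking hydrogen from PhSH and the trityl radical being capped as its sulfide; the two transient benzylic stereocentres of 5 are uncontrolled and disappear.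

Step 3
Reactants: 6 1,13-bis(3,5-dimethoxy-4-methylphenyl)tridecane
Product: 7 6,6'-(tridecane-1,13-diyl)bis(2-methoxy-3-methylcyclohexa-2,5-diene-1,4-dione)
Conditions: 30% aq. H2O2 (6 equiv), HCO2H, CH2Cl2, 0 → 25 °C
Reagents that add atoms: hydrogen peroxide, OO
Why: Performic acid arene-to-p-quinone oxidation (electrophilic hydroxylation, then oxidative demethylation), in which the only free ring positions are equivalent and each lies ortho and para to a methoxy group, so hydroxylation there and loss of methanol from the para methoxy carbon gives the 2-methoxy-3-methyl-6-alkyl-p-quinone in each ring, as in the known oxidation of 2,6-dimethoxytoluene to 2-methoxy-3-methyl-1,4-benzoquinone.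

Step 4
Reactants: 7 6,6'-(tridecane-1,13-diyl)bis(2-methoxy-3-methylcyclohexa-2,5-diene-1,4-dione)
Product: 8 1,13-bis(3-methoxy-4-methyl-2,5-dioxo-7-oxabicyclo[4.1.0]hept-3-en-1-yl)tridecane (cis-fused epoxides, mixture of rac and meso forms)
Conditions: 30% aq. H2O2 (4 equiv), Na2CO3 (cat.), THF–H2O, 0 °C
Reagents that add atoms: hydrogen peroxide, OO
Why: Weitz–Scheffer nucleophilic epoxidation, in which hydroperoxide adds to the unsubstituted β-carbon of the chain-bearing double bond (the methoxy-bearing double bond is a fully substituted, deactivated vinylogous ester) and ring closure can only give the cis-fused epoxide; the new stereocentres are uncontrolled between the two rings and are erased in step 5.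

Step 5
Reactants: 8 1,13-bis(3-methoxy-4-methyl-2,5-dioxo-7-oxabicyclo[4.1.0]hept-3-en-1-yl)tridecane
Product: 9 3,3'-(tridecane-1,13-diyl)bis(2-hydroxy-5-methoxy-6-methylcyclohexa-2,5-diene-1,4-dione)
Conditions: conc. H2SO4, 0 °C, 15 min; ice–water
Reagents that add atoms: none
Why: Acid-catalysed epoxide-to-enol isomerisation of a quinone epoxide (the phthiocol-type rearrangement), in which the epoxide opens at the tertiary chain-bearing carbon and the proton on the other epoxide carbon is lost, so the hydroxyl can only end up on the former C–H carbon next to the chain and the hydroxyquinone is the thermodynamic sink.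

**Compound list**

1 | 3,5-dimethoxy-4-methylbenzaldehyde | COc1cc(C=O)cc(OC)c1C | starting material
2 | (E)-1-(3,5-dimethoxy-4-methylbenzylidene)-2-tritylhydrazine | COc1cc(/C=N/NC(c2ccccc2)(c2ccccc2)c2ccccc2)cc(OC)c1C | intermediate
3 | 1,11-dibromoundecane | BrCCCCCCCCCCCBr | starting material
4 | lithium azo anion (lithium salt of N-deprotonated 2, not isolated) | [Li+].COc1cc(C=N[N-]C(c2ccccc2)(c2ccccc2)c2ccccc2)cc(OC)c1C | intermediate
5 | bis(trityl azo) adduct: 1,13-bis(3,5-dimethoxy-4-methylphenyl)-1,13-bis(trityldiazenyl)tridecane (diastereomer mixture, not isolated) | COc1cc(C(CCCCCCCCCCCC(N=NC(c2ccccc2)(c2ccccc2)c2ccccc2)c2cc(OC)c(C)c(OC)c2)N=NC(c2ccccc2)(c2ccccc2)c2ccccc2)cc(OC)c1C | intermediate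
6 | 1,13-bis(3,5-dimethoxy-4-methylphenyl)tridecane | COc1cc(CCCCCCCCCCCCCc2cc(OC)c(C)c(OC)c2)cc(OC)c1C | intermediate
7 | 6,6'-(tridecane-1,13-diyl)bis(2-methoxy-3-methylcyclohexa-2,5-diene-1,4-dione) | COC1=C(C)C(=O)C=C(CCCCCCCCCCCCCC2=CC(=O)C(C)=C(OC)C2=O)C1=O | intermediate
8 | 1,13-bis(3-methoxy-4-methyl-2,5-dioxo-7-oxabicyclo[4.1.0]hept-3-en-1-yl)tridecane (cis-fused epoxides, stereoisomer mixture) | COC1=C(C)C(=O)C2OC2(CCCCCCCCCCCCCC34OC3C(=O)C(C)=C(OC)C4=O)C1=O | intermediate
9 | 3,3'-(tridecane-1,13-diyl)bis(2-hydroxy-5-methoxy-6-methylcyclohexa-2,5-diene-1,4-dione), achiral | COC1=C(C)C(=O)C(O)=C(CCCCCCCCCCCCCC2=C(O)C(=O)C(C)=C(OC)C2=O)C1=O | target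

**Step count**

Total step count: 5. Longest linear sequence: 5 (from 1).

**Steps most likely to fail, with fallbacks**

Step 2 is the riskiest. The stabilised benzylic azo anion may alkylate slowly. The azo adduct may lose N2 before the thiol is present and recombine with trityl. Both ends must react. The fallback sets out from 1 and comes back at 6. Aldehyde 1 is condensed with propane-1,3-dithiol (BF3·OEt2, CH2Cl2) to give 2-(3,5-dimethoxy-4-methylphenyl)-1,3-dithiane F1. This is lithiated (n-BuLi, THF, −30 °C) and alkylated at both ends of 3 (0.48 equiv) to give 1,11-bis[2-(3,5-dimethoxy-4-methylphenyl)-1,3-dithian-2-yl]undecane F2. Desulfurisation with Raney Ni (EtOH, reflux) then delivers 6. The polarity-reversed carbon is the same, but the auxiliary is removed in a separate reductive operation.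

Step 3 is the second risk. Performic acid may over-oxidise the electron-rich rings or give o-quinone by-products, and two rings must react. The fallback sets out from 6 and comes back at 7. Treatment of 6 with NaSEt (DMF, 120 °C) removes one methyl per ring, because the phenoxide formed protects the second methoxy group, and gives 1,13-bis(3-hydroxy-5-methoxy-4-methylphenyl)tridecane F3. Teuber oxidation of the free para position with (KO3S)2NO (KH2PO4 buffer, acetone–H2O) gives 7.

Step 5 is the third risk. Concentrated H2SO4 may cleave the vinylogous methyl ester or char the material before isomerisation is complete. The fallback sets out from 7 and comes back at 9, leaving out the epoxide. Thiele–Winter acetoxylation of 7 (Ac2O, BF3·OEt2, 25 °C) puts an acetoxy group on the single free ring position and gives 1,13-bis(2,3,6-triacetoxy-5-methoxy-4-methylphenyl)tridecane F4. Methanolysis under air (K2CO3, MeOH, then dilute HCl) frees the hydroxyhydroquinone, which autoxidises to 9.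

Further compounds
F1 | step 2 | 2-(3,5-dimethoxy-4-methylphenyl)-1,3-dithiane | COc1cc(C2SCCCS2)cc(OC)c1C
F2 | step 2 | 1,11-bis[2-(3,5-dimethoxy-4-methylphenyl)-1,3-dithian-2-yl]undecane | COc1cc(C2(CCCCCCCCCCCC3(c4cc(OC)c(C)c(OC)c4)SCCCS3)SCCCS2)cc(OC)c1C
F3 | step 3 | 1,13-bis(3-hydroxy-5-methoxy-4-methylphenyl)tridecane | COc1cc(CCCCCCCCCCCCCc2cc(O)c(C)c(OC)c2)cc(O)c1C
F4 | step 5 | 1,13-bis(2,3,6-triacetoxy-5-methoxy-4-methylphenyl)tridecane | COc1c(C)c(OC(C)=O)c(OC(C)=O)c(CCCCCCCCCCCCCc2c(OC(C)=O)c(OC(C)=O)c(C)c(OC)c2OC(C)=O)c1OC(C)=O
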